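Late in both runs the readings lie flat, so take the last 3 readings of each and work with the fraction of starting complex left, not the fraction made. Incoming ligand displaces leaving ligand from starting complex, and over the first minutes of both runs the complex with one exchanged falls while isomer of the product rises.

| setting | north-west | north | flask |
|---|---|---|---|
| starting complex | 0.20 mM (fed, over 12 s) | 0.30 mM (fed, over 12 s) | 0.20 mM (fed, over 12 s) |
| incoming ligand | 0.80 mM | 0.80 mM | 0.800 mM |
| leaving ligand | 0.20 mM | 0.20 mM | 0.200 mM |
| remark | the very flask that is asked about, followed so far | run made earlier |  |
| time |  |  | 25 min |

- north-west (time / min: starting complex / %, complex with one exchanged / %, isomer of the product / %): 1.33: 6, 35, 43; 2.50: 4, 25, 59; 4.00: 4, 17, 74; 5.00: 0, 10, 77; 6.00: 5, 11, 74; 8.00: 2, 14, 80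
- north (time / min: starting complex / %, complex with one exchanged / %, isomer of the product / %): 1.50: 6, 39, 51; 3.00: 3, 21, 69; 5.00: 4, 18, 77; 6.00: 2, 14, 81; 8.00: 1, 14, 79; 10.0: 3, 12, 79

(each reading ± 2 percentage points)

- the reaction counts as stopped when no species that holds the starting complex changes by six tenths of a point or more over the second half of the time

- which holds at 25 min: what has brought the reaction to rest, or that it has not come to rest (the incoming ligand has run out first / it is still moving / forward and back rates have come level)
- share of the starting complex used up at 25 min
- complex with one exchanged at 25 min, in percent of the starting complex charged
- isomer of the product at 25 min, in percent of the starting complex charged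

Let m be the fraction of the charge still starting complex, and a the fraction read as complex with one exchanged plus isomer of the product. My first estimate lets each complex past m take one incoming ligand and release one leaving ligand. Counted in charges of complex, X is then the incoming charge minus (1 − m), L is the leaving charge plus (1 − m), and the quotient is:

(a / m) × (L / X)

North-west run: m = 2.33%, a = 88.7%, L/X = 0.654, quotient 24.8

North run: m = 2.00%, a = 93.0%, L/X = 0.976, quotient 45.4

But a flat curve might be a stall for want of ligand. It is not one on this count, since free incoming ligand stands at 3.02 charges in the north-west run and 1.69 in the north run. The harder objection is that the north-west quotient is lower than the north one. Yet a mean of 3 readings still carries 1.2 percentage points, which is large against m, so the gap may be scatter. I therefore take their geometric mean, 33.6, as the rest quotient, the apparent equilibrium constant: a over m, times free leaving over free incoming ligand, once the flask has stopped. For the flask at the asked time, my own reckoning is m = a × (L/X) / Q = 1.73%, a conversion of 98.3%.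

The forecast says forward and back rates have come level, with conversion 98% (96% to 99.7%), complex with one exchanged 10% (7% to 13.5%) and isomer of the product 81% (76% to 86%), on the ground that “Stopping with ligand left over means reversible exchange has reached equilibrium”.

The flask gives forward and back rates have come level, with conversion 98.4%, complex with one exchanged 12.1% and isomer of the product 78.8%.

    complex with one exchanged + incoming ligand ⇌ leaving ligand + complex with two exchanged (K = 0.210, k = 980 /M/s)
    complex with two exchanged + incoming ligand ⇌ leaving ligand + complex with three exchanged (K = 0.700, k = 2500 /M/s)
    complex with three exchanged + incoming ligand ⇌ leaving ligand + complex with four exchanged (K = 0.130, k = 10000 /M/s)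
    complex with one exchanged ⇌ isomer of the product (K = 6.50, k = 0.0130 /s)
    starting complex + incoming ligand ⇌ leaving ligand + complex with one exchanged (K = 5.50, k = 2100 /M/s)

The largest single effect on the conversion of this flask comes from the step between complex with one exchanged and isomer of the product: with that step taken away, conversion falls from 98.4% to 90.1%. The end of this flask has a quotient of 41.2, and the 7.48% held as complex with two, three and four exchanged enter neither a nor m. In a neighbour flask with 1.00 equiv of incoming ligand, X = m, L = 2 − m and a = 1 − m, so Q = (1 − m)(2 − m)/(m × m) gives m = 20.6%; that neighbour flask holds 19%, its quotient 41.2.

The runs were generated by integration with made-up constants, noise included.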